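The constants used here belong to no real substance; no experiment stands behind them.

Amounts first: 20 mM of substrate and 30.0 mM of reagent went into the north, south-west, south and north-east flasks, and the flasks differ in when those amounts go in.

the same everywhere: time 25 h

| run | substrate | reagent | remark |
|---|---|---|---|
| north | 20 mM | 30.0 mM | everything together at the start |
| south-west | 20 mM | 30.0 mM (fed, over 20 h) | all else is in the flask from the start; the feed brings no volume worth counting |
| south | 20 mM (fed, over 20 h) | 30.0 mM | all else is in the flask from the start; the feed brings no volume worth counting |
| north-east | 20 mM | 30.0 mM (in portions, 2, over 20 h) | first portion at the start, last at 20 h |

    target → over-reaction product (k1 = 0.137 /h)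
    substrate + reagent → target (k2 = 35.9 /M/h)
    substrate + reagent → second isomer (k3 = 2.16 /M/h)
    substrate + reagent → isomer of the product (k4 = 13.2 /M/h)
    2 reagent → homo dimer (k5 = 2.24 /M/h)

* which flask leads in share of target in target plus isomer of the product ("all alike" within 1.5 percentage points) (north / south-west / south / north-east / all alike)
* share of target in target plus isomer of the product at the end, north
* share of target in target plus isomer of the product at the end, south-west
* share of target in target plus isomer of the product at the end, south
* share of target in target plus isomer of the product at the end, north-east

To whoever takes over the bench: watch the age of the target. Substrate and reagent make target and its isomer side by side, and both rates carry the same two concentrations, so the selectivity factor stays at 2.72 target per isomer. The isomer has no step out, but the target decays with a mean life of 7.30 h. A batch of age a therefore keeps exp(-a/life), and I reckoned the share as branch·keep/(1+branch·keep).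

With half the reagent present, c(substrate) falls in about 1.30 h, shorter than that life, so I took the coupling as settled. In the north flask the target forms at the start and keeps 0.0389, which gives 9.57%. For the south-west and south flasks I assumed, as a coarse estimate, that formation spreads evenly over the 20 h of the feed, which puts the mean keep at 0.172 and gives 31.9% for south-west and 31.9% for south, one figure for two different flasks. The reagent fed to the south-west flask matches the substrate charge after 13.3 h, so formation there may end sooner than I assumed. In the north-east flask the first portion turns 75.0% of the substrate early, and the rest waits for the last portion, so the keep is 0.180, which gives 32.8%. That lies within 1.5 percentage points of my coarse figure for the feeds, so I named no leader. Do not hurry the feeds, and sample at 25 h.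

The forecast did name one, north-east, with 9.8%, 28%, 33% and 37% for north, south-west, south and north-east, holding that “the share depends only on how late the target forms”.

The simulation gave north-east, with 10.0%, 28.4%, 32.5% and 34.6% in the same order.

Striking out the path from target to over-reaction product took the gap between the north-east and north flasks from 25 points to 0 points, the largest single effect. Age against the life of 7.30 h also prices the south-west flask fed over 6.00 h: its keep is 0.0505, which gives 12.1%. That run ended at 13.7%.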